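**Strategy.** The oxolane (ring atoms O1, C2, C3, C4, C5) is opened at O1–C5 and at the bond joining C4 to its hydroxymethyl carbon. The feature exploited is that C5 is benzylic to an electron-rich 4-oxy-3,5-dimethoxyphenyl ring while the adjacent C4 bears a one-carbon oxygenated arm, so an (E)-styrene across C4=C5 can accept the C2 hydroxyl at C5 and carbon monoxide at C4. One palladium-mediated operation thus closes the ring, adds the carbon of the second arm and sets C4 and C5. The precursor is an (E)-1,4-diarylbut-3-en-1-ol whose C2 and C3 centres come from an auxiliary-controlled syn-aldol reaction and whose primary oxygen is masked as a pivalate.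

Key step: step 7

Assumption: the ring atoms are called O1, C2, C3, C4 and C5 throughout the discussion, C2 being the carbinol carbon and C5 the benzylic alkene carbon of the open-chain precursor, whatever locants the systematic names require.

Design notes:
- The primary oxygen of the key-step precursor is carried as a pivalate. It goes on the free 1,3-diol selectively, so no temporary silyl group and no strongly basic alkylation are needed. It is removed by the hydride that reduces the new ester, so the final hydrogenolysis only has to cleave two aryl benzyl ethers next to the bis-benzylic oxolane.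
- The key step is buffered with NaOAc because CuCl2 turnover releases HCl and both benzylic C–O bonds carry para-alkoxyaryl groups.

Step 1
Reactants: 1 syringaldehyde (4-hydroxy-3,5-dimethoxybenzaldehyde)
Product: 2 4-(benzyloxy)-3,5-dimethoxybenzaldehyde
Conditions: BnBr, K2CO3, DMF, 60 °C
Reagents that add atoms: benzyl bromide, BrCc1ccccc1
Why: Williamson ether synthesis, in which the phenoxide of 1 (acidified by the para formyl group) should be O-alkylated cleanly by the benzylic bromide.

Step 2
Reactants: 2 4-(benzyloxy)-3,5-dimethoxybenzaldehyde; 3 (2-carboxyethyl)triphenylphosphonium bromide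
Product: 5 (3E)-4-[4-(benzyloxy)-3,5-dimethoxyphenyl]but-3-enoic acid, via sodium 3-(triphenylphosphoranylidene)propanoate 4 (not isolated)
Conditions: NaN(SiMe3)2 (2.2 equiv), THF, 0 °C; then 2, 0 °C to rt; aq. HCl
Reagents that add atoms: none
Why: Wittig reaction of a carboxylate-bearing ylide, a reagent class that converts aromatic aldehydes into (E)-β,γ-unsaturated acids whose alkene stays conjugated with the arene, the acid being purified by base extraction and crystallisation.

Step 3
Reactants: 5 (3E)-4-[4-(benzyloxy)-3,5-dimethoxyphenyl]but-3-enoic acid; 6 (4S)-4-benzyl-1,3-oxazolidin-2-one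
Product: 8 (4S)-4-benzyl-3-{(3E)-4-[4-(benzyloxy)-3,5-dimethoxyphenyl]but-3-enoyl}-1,3-oxazolidin-2-one, via mixed pivalic anhydride 7 (not isolated)
Conditions: t-BuCOCl, Et3N, THF, −20 °C; then LiCl, 6, −20 °C to rt
Reagents that add atoms: none
Why: N-acylation of the auxiliary through a mixed anhydride, in which LiCl-assisted attack of 6 should occur at the less hindered acyl group under conditions mild enough to leave the styrene-conjugated alkene in place.

Step 4
Reactants: 8 (4S)-4-benzyl-3-{(3E)-4-[4-(benzyloxy)-3,5-dimethoxyphenyl]but-3-enoyl}-1,3-oxazolidin-2-one; 2 4-(benzyloxy)-3,5-dimethoxybenzaldehyde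
Product: 11 (4S)-4-benzyl-3-[(2S,3E)-4-[4-(benzyloxy)-3,5-dimethoxyphenyl]-2-{(S)-[4-(benzyloxy)-3,5-dimethoxyphenyl](hydroxy)methyl}but-3-enoyl]-1,3-oxazolidin-2-one, via dibutylboron Z-dienolate 9 (not isolated), via dibutylboron aldolate 10 (not isolated)
Conditions: n-Bu2BOTf, i-Pr2NEt, CH2Cl2, −78 to 0 °C; 2, −78 to 0 °C; then pH 7 buffer, MeOH, 30% H2O2, 0 °C
Reagents that add atoms: none
Why: Evans syn-aldol reaction, in which soft enolisation gives the Z-configured boron dienolate that should react at its α-carbon through a closed Zimmerman–Traxler chair on the face away from the benzyl group of the (S)-auxiliary, setting the carbinol centre (S) and the α-centre (S) in a syn relationship.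

Step 5
Reactants: 11 (4S)-4-benzyl-3-[(2S,3E)-4-[4-(benzyloxy)-3,5-dimethoxyphenyl]-2-{(S)-[4-(benzyloxy)-3,5-dimethoxyphenyl](hydroxy)methyl}but-3-enoyl]-1,3-oxazolidin-2-one
Product: 12 (1S,2R)-1-[4-(benzyloxy)-3,5-dimethoxyphenyl]-2-{(E)-2-[4-(benzyloxy)-3,5-dimethoxyphenyl]ethenyl}propane-1,3-diol
Conditions: LiBH4, MeOH (1 equiv), THF, 0 °C
Reagents that add atoms: none
Why: reductive removal of the auxiliary by hydride reduction of the exocyclic imide carbonyl, which turns the α-centre into a non-epimerisable carbon while the styrene and the aryl benzyl ethers are inert to LiBH4.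

Step 6
Reactants: 12 (1S,2R)-1-[4-(benzyloxy)-3,5-dimethoxyphenyl]-2-{(E)-2-[4-(benzyloxy)-3,5-dimethoxyphenyl]ethenyl}propane-1,3-diol
Product: 13 (2R,3E)-4-[4-(benzyloxy)-3,5-dimethoxyphenyl]-2-{(S)-[4-(benzyloxy)-3,5-dimethoxyphenyl](hydroxy)methyl}but-3-en-1-yl 2,2-dimethylpropanoate
Conditions: t-BuCOCl (1.1 equiv), pyridine, CH2Cl2, 0 °C
Reagents that add atoms: pivaloyl chloride, CC(C)(C)C(Cl)=O
Why: selective acylation (esterification), in which the bulky acid chloride should take the unhindered primary hydroxyl and leave free the secondary benzylic hydroxyl that serves as the nucleophile of step 7.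

Step 7
Reactants: 13 (2R,3E)-4-[4-(benzyloxy)-3,5-dimethoxyphenyl]-2-{(S)-[4-(benzyloxy)-3,5-dimethoxyphenyl](hydroxy)methyl}but-3-en-1-yl 2,2-dimethylpropanoate; 14 carbon monoxide
Product: 17 methyl (2S,3S,4R,5S)-2,5-bis[4-(benzyloxy)-3,5-dimethoxyphenyl]-4-{[(2,2-dimethylpropanoyl)oxy]methyl}oxolane-3-carboxylate (all-trans), via ring alkylpalladium chloride 15 (not isolated), via ring acylpalladium chloride 16 (not isolated)
Conditions: PdCl2(MeCN)2 (10 mol %), CuCl2 (3 equiv), NaOAc (3 equiv), CO (1 atm), MeOH/CH2Cl2, 0 °C to rt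
Reagents that add atoms: methanol (SMILES CO)
Why: Proposed new method: the alkene of 13 should bind to divalent palladium and be attacked at benzylic C5 by the C2 hydroxyl from the face opposite the metal, carbon monoxide should then enter the C4–Pd bond of alkylpalladium 15 with retention of configuration, and methanol should cleave acylpalladium 16 to ester 17 and zerovalent palladium, which CuCl2 reoxidises; the nearest precedents in type are iodine-induced 5-endo-trig etherification of (E)-homoallylic alcohols, which gives 2,5-trans-3-iodooxolanes, and the PdCl2/CuCl2/CO/MeOH oxycarbonylation of hydroxy alkenes, known for exo ring closures. The oxolane closes in the 5-endo-trig mode, which the 4-benzyloxy-3,5-dimethoxyphenyl group should make accessible by letting positive charge build at C5 of the palladium-bound alkene. C5 is set by the choice of alkene face: in an envelope-like transition state the C2 aryl group and the C3 pivaloyloxymethyl arm lie pseudo-equatorial, which puts the C5 aryl group trans to the C2 aryl group and the metal trans to the C3 arm. C4 follows from the (E)-geometry, the anti mode of oxypalladation and retentive CO insertion, so the ester comes out trans to both of its neighbours. The step needs attack of oxygen at C5 to win over 4-exo attack at C4 and over acylpalladation by an alkoxycarbonylpalladium species formed at the hydroxyl, which the benzylic bias and only one atmosphere of CO should secure, and it needs CO insertion to outrun β-hydride elimination toward C3 or C5, which the CO-saturated medium secures. NaOAc takes up the HCl of copper turnover so that the acid-labile benzylic C–O bonds at C2 and C5 are not ionised, and the pivalate keeps the primary oxygen from competing for C5.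

Step 8
Reactants: 17 methyl (2S,3S,4R,5S)-2,5-bis[4-(benzyloxy)-3,5-dimethoxyphenyl]-4-{[(2,2-dimethylpropanoyl)oxy]methyl}oxolane-3-carboxylate
Product: 18 [(2S,3R,4R,5S)-2,5-bis[4-(benzyloxy)-3,5-dimethoxyphenyl]oxolane-3,4-diyl]dimethanol
Conditions: LiAlH4, THF, 0 °C to rt
Reagents that add atoms: none
Why: hydride reduction of esters, in which LiAlH4 turns the methyl ester into the second hydroxymethyl group and cleaves the pivalate in the same operation while the aryl benzyl ethers, the oxolane and the four stereocentres are untouched.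

Step 9
Reactants: 18 [(2S,3R,4R,5S)-2,5-bis[4-(benzyloxy)-3,5-dimethoxyphenyl]oxolane-3,4-diyl]dimethanol
Product: 19 huazhongilexin (4,4'-[(2S,3R,4R,5S)-3,4-bis(hydroxymethyl)oxolane-2,5-diyl]bis(2,6-dimethoxyphenol))
Conditions: H2 (1 atm), Pd/C, EtOAc/MeOH, rt
Reagents that add atoms: none
Why: catalytic hydrogenolysis, in which the two aryl benzyl ethers should cleave quickly under one atmosphere of hydrogen so that the reaction can be stopped before the cyclic benzylic C–O bonds of the oxolane are attacked.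

**Compound list**

1 | syringaldehyde (4-hydroxy-3,5-dimethoxybenzaldehyde) | COc1cc(C=O)cc(OC)c1O | starting material
2 | 4-(benzyloxy)-3,5-dimethoxybenzaldehyde | COc1cc(C=O)cc(OC)c1OCc1ccccc1 | intermediate
3 | (2-carboxyethyl)triphenylphosphonium bromide | [Br-].OC(=O)CC[P+](c1ccccc1)(c1ccccc1)c1ccccc1 | starting material
4 | sodium 3-(triphenylphosphoranylidene)propanoate (ylide) | [Na+].[O-]C(=O)CC=P(c1ccccc1)(c1ccccc1)c1ccccc1 | intermediate
5 | (3E)-4-[4-(benzyloxy)-3,5-dimethoxyphenyl]but-3-enoic acid | OC(=O)C/C=C/c1cc(OC)c(OCc2ccccc2)c(OC)c1 | intermediate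
6 | (4S)-4-benzyl-1,3-oxazolidin-2-one | O=C1N[C@@H](Cc2ccccc2)CO1 | starting material
7 | (3E)-4-[4-(benzyloxy)-3,5-dimethoxyphenyl]but-3-enoic 2,2-dimethylpropanoic anhydride (mixed pivalic anhydride) | CC(C)(C)C(=O)OC(=O)C/C=C/c1cc(OC)c(OCc2ccccc2)c(OC)c1 | intermediate
8 | (4S)-4-benzyl-3-{(3E)-4-[4-(benzyloxy)-3,5-dimethoxyphenyl]but-3-enoyl}-1,3-oxazolidin-2-one | O=C(C/C=C/c1cc(OC)c(OCc2ccccc2)c(OC)c1)N1[C@@H](Cc2ccccc2)COC1=O | intermediate
9 | (4S)-4-benzyl-3-{(1Z,3E)-4-[4-(benzyloxy)-3,5-dimethoxyphenyl]-1-[(dibutylboranyl)oxy]buta-1,3-dien-1-yl}-1,3-oxazolidin-2-one (dibutylboron Z-dienolate) | CCCCB(CCCC)O/C(=C\C=C\c1cc(OC)c(OCc2ccccc2)c(OC)c1)N1[C@@H](Cc2ccccc2)COC1=O | intermediate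
10 | O-dibutylboranyl derivative of 11 (dibutylboron aldolate) | CCCCB(CCCC)O[C@H](c1cc(OC)c(OCc2ccccc2)c(OC)c1)[C@@H](C(=O)N1[C@@H](Cc2ccccc2)COC1=O)/C=C/c1cc(OC)c(OCc2ccccc2)c(OC)c1 | intermediate
11 | (4S)-4-benzyl-3-[(2S,3E)-4-[4-(benzyloxy)-3,5-dimethoxyphenyl]-2-{(S)-[4-(benzyloxy)-3,5-dimethoxyphenyl](hydroxy)methyl}but-3-enoyl]-1,3-oxazolidin-2-one | O[C@H](c1cc(OC)c(OCc2ccccc2)c(OC)c1)[C@@H](C(=O)N1[C@@H](Cc2ccccc2)COC1=O)/C=C/c1cc(OC)c(OCc2ccccc2)c(OC)c1 | intermediate
12 | (1S,2R)-1-[4-(benzyloxy)-3,5-dimethoxyphenyl]-2-{(E)-2-[4-(benzyloxy)-3,5-dimethoxyphenyl]ethenyl}propane-1,3-diol | O[C@H](c1cc(OC)c(OCc2ccccc2)c(OC)c1)[C@@H](CO)/C=C/c1cc(OC)c(OCc2ccccc2)c(OC)c1 | intermediate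
13 | (2R,3E)-4-[4-(benzyloxy)-3,5-dimethoxyphenyl]-2-{(S)-[4-(benzyloxy)-3,5-dimethoxyphenyl](hydroxy)methyl}but-3-en-1-yl 2,2-dimethylpropanoate, the (1S,2R,3E)-1,4-diarylbut-3-en-1-ol with a pivaloyloxymethyl group at its C2 | O[C@H](c1cc(OC)c(OCc2ccccc2)c(OC)c1)[C@@H](COC(=O)C(C)(C)C)/C=C/c1cc(OC)c(OCc2ccccc2)c(OC)c1 | intermediate
14 | carbon monoxide | [C-]#[O+] | starting material
15 | all-trans ring alkylpalladium chloride, palladium on ring atom C4 (further ligands omitted) | COc1cc([C@H]2O[C@H](c3cc(OC)c(OCc4ccccc4)c(OC)c3)[C@@H]([Pd]Cl)[C@@H]2COC(=O)C(C)(C)C)cc(OC)c1OCc1ccccc1 | intermediate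
16 | all-trans ring acylpalladium chloride, acyl group on ring atom C4 (further ligands omitted) | COc1cc([C@H]2O[C@H](c3cc(OC)c(OCc4ccccc4)c(OC)c3)[C@@H](C(=O)[Pd]Cl)[C@@H]2COC(=O)C(C)(C)C)cc(OC)c1OCc1ccccc1 | intermediate
17 | methyl (2S,3S,4R,5S)-2,5-bis[4-(benzyloxy)-3,5-dimethoxyphenyl]-4-{[(2,2-dimethylpropanoyl)oxy]methyl}oxolane-3-carboxylate (all-trans) | COc1cc([C@H]2O[C@H](c3cc(OC)c(OCc4ccccc4)c(OC)c3)[C@@H](C(=O)OC)[C@@H]2COC(=O)C(C)(C)C)cc(OC)c1OCc1ccccc1 | intermediate
18 | [(2S,3R,4R,5S)-2,5-bis[4-(benzyloxy)-3,5-dimethoxyphenyl]oxolane-3,4-diyl]dimethanol | COc1cc([C@H]2O[C@H](c3cc(OC)c(OCc4ccccc4)c(OC)c3)[C@@H](CO)[C@@H]2CO)cc(OC)c1OCc1ccccc1 | intermediate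
19 | huazhongilexin, 4,4'-[(2S,3R,4R,5S)-3,4-bis(hydroxymethyl)oxolane-2,5-diyl]bis(2,6-dimethoxyphenol) | COc1cc([C@H]2O[C@H](c3cc(OC)c(O)c(OC)c3)[C@@H](CO)[C@@H]2CO)cc(OC)c1O | target

**Step count and risks**

Total step count: 9. Longest linear sequence: 9 steps (1 → 2 → 5 → 8 → 11 → 12 → 13 → 17 → 18 → 19).

Steps most likely to fail:

Step 7 (bears the label). The hydroxyl may fail to add in the endo sense to the palladium-bound styrene. Carbonylation at oxygen followed by exo acylpalladation (lactone formation), addition of solvent methanol, or β-hydride elimination from the ring alkylpalladium would divert the material. Acid released on copper turnover could also ionise the benzylic centres and erode the configuration at C2 or C5. The fallback uses known chemistry, sets out from 13 and comes back at 17. 5-endo-trig iodoetherification of 13 (I2, NaHCO3, MeCN, 0 °C) should give, by the same anti addition across the (E)-alkene, the all-trans iodide [(2S,3R,4S,5R)-2,5-bis[4-(benzyloxy)-3,5-dimethoxyphenyl]-4-iodooxolan-3-yl]methyl 2,2-dimethylpropanoate F1. Light-induced atom-transfer alkoxycarbonylation of this secondary iodide (CO 45 atm, MeOH, Et3N, Pd(PPh3)4, xenon lamp) should then give 17, the ring radical at C4 taking up CO on the face away from both flanking substituents.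

Step 4. The extended boron dienolate may react through its γ-carbon or lose the position of its alkene, the electron-rich aldehyde may add sluggishly, and the aldolate may undergo retro-aldol cleavage during the oxidative work-up. The fallback sets out from 6 and 2, comes back at 12, and attaches the styrene only after the aldol reaction. N-Acylation of 6 (n-BuLi, crotonyl chloride, THF, −78 °C) gives (4S)-4-benzyl-3-[(2E)-but-2-enoyl]-1,3-oxazolidin-2-one F2. Its boron dienolate (n-Bu2BOTf, Et3N), an α-selective aldol partner, should add to 2 to give the α-vinyl syn-aldol adduct (4S)-4-benzyl-3-[(2S)-2-{(S)-[4-(benzyloxy)-3,5-dimethoxyphenyl](hydroxy)methyl}but-3-enoyl]-1,3-oxazolidin-2-one F3. LiBH4 then gives (1S,2R)-1-[4-(benzyloxy)-3,5-dimethoxyphenyl]-2-ethenylpropane-1,3-diol F4. Wittig methylenation of 2 (Ph3PCH3Br, KOt-Bu, THF) gives 2-(benzyloxy)-5-ethenyl-1,3-dimethoxybenzene F5. Olefin cross-metathesis of F4 with an excess of F5 (second-generation Grubbs catalyst, CH2Cl2, 40 °C) should give the (E)-alkene 12.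

Step 2. The olefination may stall or give an E/Z mixture, because the doubly deprotonated phosphonium salt is a strong base and the aldehyde is electron-rich. The fallback sets out from 2 and comes back at 5. Wittig reaction of 2 with the ylide from (methoxymethyl)triphenylphosphonium chloride and KOt-Bu gives the enol ether 2-(benzyloxy)-1,3-dimethoxy-5-(2-methoxyethenyl)benzene F6. Mild acid hydrolysis (aqueous HCl, THF) gives [4-(benzyloxy)-3,5-dimethoxyphenyl]acetaldehyde F7. Knoevenagel condensation of F7 with malonic acid under Linstead conditions (N-methylmorpholine or pyridine, 90 °C) should give the (E)-β,γ-unsaturated acid 5 by decarboxylation with the alkene settling in conjugation with the aryl ring.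

**Further compounds**

F1 | step 7 | [(2S,3R,4S,5R)-2,5-bis[4-(benzyloxy)-3,5-dimethoxyphenyl]-4-iodooxolan-3-yl]methyl 2,2-dimethylpropanoate (all-trans) | COc1cc([C@H]2O[C@H](c3cc(OC)c(OCc4ccccc4)c(OC)c3)[C@@H](I)[C@@H]2COC(=O)C(C)(C)C)cc(OC)c1OCc1ccccc1
F2 | step 4 | (4S)-4-benzyl-3-[(2E)-but-2-enoyl]-1,3-oxazolidin-2-one | C/C=C/C(=O)N1[C@@H](Cc2ccccc2)COC1=O
F3 | step 4 | (4S)-4-benzyl-3-[(2S)-2-{(S)-[4-(benzyloxy)-3,5-dimethoxyphenyl](hydroxy)methyl}but-3-enoyl]-1,3-oxazolidin-2-one | O[C@H](c1cc(OC)c(OCc2ccccc2)c(OC)c1)[C@@H](C(=O)N1[C@@H](Cc2ccccc2)COC1=O)C=C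
F4 | step 4 | (1S,2R)-1-[4-(benzyloxy)-3,5-dimethoxyphenyl]-2-ethenylpropane-1,3-diol | O[C@H](c1cc(OC)c(OCc2ccccc2)c(OC)c1)[C@@H](CO)C=C
F5 | step 4 | 2-(benzyloxy)-5-ethenyl-1,3-dimethoxybenzene | C=Cc1cc(OC)c(OCc2ccccc2)c(OC)c1
F6 | step 2 | 2-(benzyloxy)-1,3-dimethoxy-5-(2-methoxyethenyl)benzene (E/Z mixture) | COC=Cc1cc(OC)c(OCc2ccccc2)c(OC)c1
F7 | step 2 | [4-(benzyloxy)-3,5-dimethoxyphenyl]acetaldehyde | O=CCc1cc(OC)c(OCc2ccccc2)c(OC)c1
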